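(The runs stem from a simulated flask for substances that don't exist; noise was put on by code.)

**Easy start.** I begin by adding two columns of this flask's run, electrophile and product.

| flask | electrophile | nucleophile | free base | protic impurity | scavenger | remark | time |
|---|---|---|---|---|---|---|---|
| maple | 5 mM | 0.90 equiv | 1.2 equiv | 0.50 mM | 1 equiv | the very flask that is asked about, followed so far |  |
| flask | 5.0 mM | 0.900 equiv | 1.20 equiv | 0.500 mM | 1.00 equiv |  | 1.5 h |

- maple (time / min: electrophile / %, product / %): 2.00: 41.2, 49.2; 5.00: 28.4, 61.3; 10.0: 20.2, 69.6; 15.0: 16.3, 74.3; 20.0: 13.5, 76.3; 25.0: 12.4, 77.6

(scatter of a reading: 0.5 percentage points)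

- in percentages every species weighs as the electrophile in it: one homo dimer counts as two
- for acid set free the idle adduct is counted in
- what may be going on: electrophile + nucleophile -> acid set free + product; nucleophile + acid set free <-> protonated nucleophile; acid set free + free base <-> salt of the base; electrophile + protic impurity -> quenched substrate; electrophile + acid set free <-> idle adduct; acid set free + scavenger -> scavenged by-product; 2 electrophile -> homo dimer
- the earlier runs do not show how much of nucleophile is bound; that part of a forecast is a guess

* part of the electrophile that has reacted at 1.5 h
* share of the unused nucleophile that is free and not bound as protonated nucleophile, at 1.5 h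

**The level.** The sum is 90.4% at 2.00 min and 90.0% at 25.0 min, flat within the scatter. The missing part is about what the protic impurity can take, 10.0% of the electrophile. I therefore define the product level: with the impurity taking its whole charge, it is the smaller of the nucleophile charge and the electrophile that remains, as a percentage of the electrophile charged. Here the two tie at 4.50 mM and 4.50 mM, so the level is 90.0%.

**The curve.** Over the first 2.00 min the readings put the fall of electrophile at 0.294 min⁻¹ of the charge on average, and at that reading it already stands below product, so the curves cross earlier. A knee follows. Between 15.0 min and 25.0 min the fall is 0.003900 min⁻¹. Product climbs towards the level, short of it by about the electrophile still left.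

**The forecast.** It gives 95% reacted and 18% free, with this caution: “A slow scavenger could raise both answers”. On my level, its 95% means product near 85.0%.

**The flask.** It gives 96.9% reacted and 23.9% free, 5.9 percentage points above the forecast.

    electrophile + nucleophile → acid set free + product (k = 6.00 M⁻¹ s⁻¹)
    nucleophile + acid set free ⇌ protonated nucleophile, settled at all times (K = 4.40 × 10⁵ M⁻¹)
    acid set free + free base ⇌ salt of the base (K = 41000 M⁻¹, k = 270 M⁻¹ s⁻¹)
    electrophile + protic impurity → quenched substrate (k = 12.0 M⁻¹ s⁻¹)
    electrophile + acid set free ⇌ idle adduct, settled at all times (K = 700 M⁻¹)
    acid set free + scavenger → scavenged by-product (k = 14.0 M⁻¹ s⁻¹)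
    2 electrophile → homo dimer (k = 0.00280 M⁻¹ s⁻¹)

In this flask at 1.50 h product is 86.6%, which is 3.4 points under the level, with 3.11% electrophile left; at 15.0 h it stands at 89.7%. In the neighbour charged with 0.360 equiv of nucleophile, the limiting reagent, the same reckoning gives a level of 36.0%. That neighbour holds 36.0% product at 1.50 h, with 0% of its nucleophile and 50% of its electrophile left.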